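## Retrosynthetic overview

1. Feature: on ring B (O1–C2–C3–C3a–C7a) the ester oxygen O3 on C3 and the acrolein α-carbon Cα on C2 are cis, and the aldehyde carbon is bonded to Cα. The chain O3–C(=O)–Cα–C2–C3 is therefore a masked γ-lactone (ring C) cis-fused to ring B across C2–C3, with its carbonyl as the later CHO.
2. Target 21 ⇐ α-methylene lactone 13 (reductive opening, silylation of CH2OH, acylation of O3, unmasking and reduction of the ketone, acetylation, desilylation, oxidation) ⇐ lactone 9 (Mannich methylenation).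
3. 9 ⇐ O3 diazoacetate 8: the C2–Cα bond and ring C are formed by intramolecular dirhodium carbene insertion into the C2–H bond cis to O3.
4. 8 ⇐ (R)-alcohol 5 ⇐ commercial 5-bromobenzofuran-3(2H)-one 1 (asymmetric transfer hydrogenation, then Stille coupling with in situ ketalisation of the acetyl equivalent).
5. Ring order: rings A and B come with 1; ring C is closed in step 5 and opened in step 7. Stereocentres: C3 (step 1), C2 (step 5), side-chain carbinol (step 11).

Key step: step 5

Remark: locants (O1, C2, C3, C5, O3, Cα) are those of the 2,3-dihydrobenzofuran of the target; the (S,S)-TsDPEN ruthenium catalyst is assumed to reduce both aryl ketones in the facial sense known for 1-indanone and acetophenone, which corresponds to (R) at C3 and (S) at the side-chain carbinol.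

## Route

Step 1
Reactants: 1 5-bromobenzofuran-3(2H)-one
Product: 2 (R)-5-bromo-2,3-dihydrobenzofuran-3-ol
Conditions: RuCl[(S,S)-TsDPEN](p-cymene) (1 mol %), HCO2H/Et3N (5:2), EtOAc, 25 °C
Reagents that add atoms: none
Why: Noyori asymmetric transfer hydrogenation of a cyclic aryl ketone, in which the catalyst tells the ketone faces apart through the aryl/CH2 pair as in 1-indanone and should give the (R)-carbinol at C3 by catalyst control.

Step 2
Reactants: 2 (R)-5-bromo-2,3-dihydrobenzofuran-3-ol; 3 tributyl(1-ethoxyvinyl)stannane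
Product: 5 (R)-5-(2-methyl-1,3-dioxolan-2-yl)-2,3-dihydrobenzofuran-3-ol, via enol ether 4 (not isolated)
Conditions: Pd(PPh3)4 (5 mol %), toluene, 100 °C; then HOCH2CH2OH (10 equiv), PPTS (0.1 equiv), THF, 20 °C
Reagents that add atoms: tributyl(1-ethoxyvinyl)stannane (3), CCCC[Sn](CCCC)(CCCC)C(=C)OCC; ethylene glycol, OCCO
Why: Stille coupling of the aryl bromide gives the α-ethoxystyrene 4, and acid-catalysed addition of the diol with loss of ethanol (transketalisation of an enol ether) should give the dioxolane without passing through the free ketone and without touching C3.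

Step 3
Reactants: 5 (R)-5-(2-methyl-1,3-dioxolan-2-yl)-2,3-dihydrobenzofuran-3-ol; 6 bromoacetyl bromide
Product: 7 (R)-5-(2-methyl-1,3-dioxolan-2-yl)-2,3-dihydrobenzofuran-3-yl bromoacetate
Conditions: pyridine (1.5 equiv), CH2Cl2, −20 → 0 °C
Reagents that add atoms: bromoacetyl bromide (6), BrCC(Br)=O
Why: O-acylation of the secondary alcohol by the acid bromide (nucleophilic acyl substitution) leaves the C3–O bond and thus the (R) centre intact, and pyridine takes up the HBr so that the ketal should survive.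

Step 4
Reactants: 7 (R)-5-(2-methyl-1,3-dioxolan-2-yl)-2,3-dihydrobenzofuran-3-yl bromoacetate
Product: 8 (R)-5-(2-methyl-1,3-dioxolan-2-yl)-2,3-dihydrobenzofuran-3-yl diazoacetate
Conditions: TsNHNHTs (2 equiv), DBU (5 equiv), THF, 0 °C
Reagents that add atoms: N,N'-ditosylhydrazine, Cc1ccc(cc1)S(=O)(=O)NNS(=O)(=O)c1ccc(C)cc1
Why: Fukuyama diazoacetate synthesis, in which the ditosylhydrazine anion is N-alkylated by the bromoacetate and base then expels two sulfinates, under conditions mild enough for the benzylic ester and the ketal.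

Step 5
Reactants: 8 (R)-5-(2-methyl-1,3-dioxolan-2-yl)-2,3-dihydrobenzofuran-3-yl diazoacetate
Product: 9 (3aR,8bR)-7-(2-methyl-1,3-dioxolan-2-yl)-3a,8b-dihydrofuro[3,2-b]benzofuran-2(3H)-one
Conditions: Rh2(MEPY)4 (dirhodium tetrakis[methyl 2-oxopyrrolidine-5-carboxylate], 1 mol %, enantiomer matched to the C3 configuration of 8), CH2Cl2, reflux, 8 added over 10 h (final 0.01 M)
Reagents that add atoms: none
Why: Dinitrogen is expelled at the dirhodium core, and the metal carbene attacks the C2–H bond cis to O3 in a concerted, asynchronous three-centre insertion in which the positive charge building up on C2 is carried by the lone pair of O1. The closest known reaction type is the dirhodium carboxamidate-catalysed insertion of secondary alkyl and 2-alkoxyethyl diazoacetates into C–H bonds next to an ether oxygen to give γ-lactones. Ring C closes as a five-membered ring by 1,5-insertion and can only be cis-fused to ring B, because a trans-fused bicyclo[3.3.0] lactone is too strained. The new stereocentre C2 is therefore set by the existing (R)-C3 (substrate control): of the two C2 hydrogens only the one on the face of O3 lies within reach of the tethered carbene, which should give (2R), 3aR in the lactone. The step needs site selectivity for C2–H over cycloaddition to ring A (Buchner reaction), over four-membered ring formation at C3–H, over attack on O1 and over carbene dimerisation; the weakly electrophilic carboxamidate carbene, the activation of C2–H by O1, the short ester tether and slow addition at high dilution are meant to secure it.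

Step 6
Reactants: 9 (3aR,8bR)-7-(2-methyl-1,3-dioxolan-2-yl)-3a,8b-dihydrofuro[3,2-b]benzofuran-2(3H)-one
Product: 13 (3aR,8bR)-3-methylene-7-(2-methyl-1,3-dioxolan-2-yl)-3a,8b-dihydrofuro[3,2-b]benzofuran-2(3H)-one, via lithium enolate 10 (not isolated), via Mannich base 11 (not isolated), via ammonium iodide 12 (not isolated)
Conditions: LiN(iPr)2 (1.05 equiv), THF, −78 °C, 15 min; [Me2N=CH2]I (3 equiv), −78 → −30 °C; then MeI, MeOH, 20 °C; then aq. NaHCO3, CH2Cl2, 20 °C
Reagents that add atoms: N,N-dimethylmethyleneiminium iodide, C=[N+](C)C.[I-]; iodomethane, CI (its methyl leaves again with trimethylamine); LiN(iPr)2, [Li+].CC(C)[N-]C(C)C (lithium only in 10)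
Why: Mannich reaction of the kinetic lactone enolate followed by quaternisation and E1cB loss of trimethylamine (α-methylenation of a lactone), in which the enolate is made and trapped cold and without excess base so that expulsion of the β-aryloxide O1 should not compete, and the freely rotating ammonium group is then the better leaving group for the exocyclic alkene.

Step 7
Reactants: 13 (3aR,8bR)-3-methylene-7-(2-methyl-1,3-dioxolan-2-yl)-3a,8b-dihydrofuro[3,2-b]benzofuran-2(3H)-one
Product: 14 (2R,3R)-2-(3-hydroxyprop-1-en-2-yl)-5-(2-methyl-1,3-dioxolan-2-yl)-2,3-dihydrobenzofuran-3-ol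
Conditions: iBu2AlH (4 equiv), THF, −78 → −20 °C; aqueous work-up
Reagents that add atoms: none
Why: 1,2-Reduction of the α-methylene lactone by the aluminium hydride through the lactol to the allylic 1,4-diol, which touches no stereocentre, while THF tempers the Lewis acidity of the reagent towards the ketal.

Step 8
Reactants: 14 (2R,3R)-2-(3-hydroxyprop-1-en-2-yl)-5-(2-methyl-1,3-dioxolan-2-yl)-2,3-dihydrobenzofuran-3-ol
Product: 15 (2R,3R)-2-[3-(tert-butyldiphenylsilyloxy)prop-1-en-2-yl]-5-(2-methyl-1,3-dioxolan-2-yl)-2,3-dihydrobenzofuran-3-ol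
Conditions: TBDPSCl (1.05 equiv), imidazole (2 equiv), CH2Cl2, 0 °C
Reagents that add atoms: tert-butyl(chloro)diphenylsilane, CC(C)(C)[Si](Cl)(c1ccccc1)c1ccccc1
Why: Sterically controlled silylation, in which the bulky silyl chloride should react with the primary allylic alcohol far faster than with the hindered secondary benzylic C3 alcohol.

Step 9
Reactants: 15 (2R,3R)-2-[3-(tert-butyldiphenylsilyloxy)prop-1-en-2-yl]-5-(2-methyl-1,3-dioxolan-2-yl)-2,3-dihydrobenzofuran-3-ol
Product: 16 (2R,3R)-2-[3-(tert-butyldiphenylsilyloxy)prop-1-en-2-yl]-5-(2-methyl-1,3-dioxolan-2-yl)-2,3-dihydrobenzofuran-3-yl 3-methylbutanoate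
Conditions: isovaleryl chloride (1.5 equiv), pyridine, DMAP (0.1 equiv), CH2Cl2, 0 → 20 °C
Reagents that add atoms: 3-methylbutanoyl chloride, CC(C)CC(Cl)=O
Why: DMAP-catalysed acylation (nucleophilic acyl substitution) of the only free hydroxyl, which does not break the C3–O bond and so retains (R)-C3.

Step 10
Reactants: 16 (2R,3R)-2-[3-(tert-butyldiphenylsilyloxy)prop-1-en-2-yl]-5-(2-methyl-1,3-dioxolan-2-yl)-2,3-dihydrobenzofuran-3-yl 3-methylbutanoate
Product: 17 (2R,3R)-5-acetyl-2-[3-(tert-butyldiphenylsilyloxy)prop-1-en-2-yl]-2,3-dihydrobenzofuran-3-yl 3-methylbutanoate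
Conditions: PPTS (0.2 equiv), acetone/H2O (10:1), 20 °C
Reagents that add atoms: water, O
Why: Acid-catalysed ketal hydrolysis through an oxocarbenium ion stabilised by the para ring oxygen O1, so that the dioxolane should open under acid mild enough for the TBDPS ether, the isovalerate and the benzylic C3–O bond.

Step 11
Reactants: 17 (2R,3R)-5-acetyl-2-[3-(tert-butyldiphenylsilyloxy)prop-1-en-2-yl]-2,3-dihydrobenzofuran-3-yl 3-methylbutanoate
Product: 18 (2R,3R)-2-[3-(tert-butyldiphenylsilyloxy)prop-1-en-2-yl]-5-[(1S)-1-hydroxyethyl]-2,3-dihydrobenzofuran-3-yl 3-methylbutanoate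
Conditions: RuCl[(S,S)-TsDPEN](p-cymene) (2 mol %), HCO2H/Et3N (5:2), CH2Cl2, 30 °C
Reagents that add atoms: none
Why: Noyori asymmetric transfer hydrogenation of the aryl methyl ketone, where catalyst control (aryl versus methyl, as with acetophenone) should give the (S)-carbinol and the outer-sphere hydride transfer leaves the alkene, the ester and the silyl ether alone.

Step 12
Reactants: 18 (2R,3R)-2-[3-(tert-butyldiphenylsilyloxy)prop-1-en-2-yl]-5-[(1S)-1-hydroxyethyl]-2,3-dihydrobenzofuran-3-yl 3-methylbutanoate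
Product: 19 (2R,3R)-5-[(1S)-1-acetoxyethyl]-2-[3-(tert-butyldiphenylsilyloxy)prop-1-en-2-yl]-2,3-dihydrobenzofuran-3-yl 3-methylbutanoate
Conditions: Ac2O (2 equiv), pyridine, DMAP (0.05 equiv), CH2Cl2, 0 °C
Reagents that add atoms: acetic anhydride, CC(=O)OC(C)=O
Why: DMAP-catalysed O-acetylation with retention, since the carbinol C–O bond is not broken and the basic medium avoids ionisation of the electron-rich benzylic centre.

Step 13
Reactants: 19 (2R,3R)-5-[(1S)-1-acetoxyethyl]-2-[3-(tert-butyldiphenylsilyloxy)prop-1-en-2-yl]-2,3-dihydrobenzofuran-3-yl 3-methylbutanoate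
Product: 20 (2R,3R)-5-[(1S)-1-acetoxyethyl]-2-(3-hydroxyprop-1-en-2-yl)-2,3-dihydrobenzofuran-3-yl 3-methylbutanoate
Conditions: Bu4NF (3 equiv), AcOH (3 equiv), THF, 0 → 20 °C
Reagents that add atoms: none
Why: Fluoride-induced cleavage of the silyl ether driven by Si–F bond formation, buffered with acetic acid so that the liberated alkoxide is protonated at once and neither acyl migration nor ester cleavage should occur.

Step 14
Reactants: 20 (2R,3R)-5-[(1S)-1-acetoxyethyl]-2-(3-hydroxyprop-1-en-2-yl)-2,3-dihydrobenzofuran-3-yl 3-methylbutanoate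
Product: 21 (2R,3R)-5-[(1S)-1-acetoxyethyl]-2-(3-oxoprop-1-en-2-yl)-2,3-dihydrobenzofuran-3-yl 3-methylbutanoate (CNP0252902.1)
Conditions: activated MnO2 (20 equiv), CH2Cl2, 20 °C
Reagents that add atoms: none
Why: Selective oxidation of the primary allylic alcohol to the enal on MnO2 under neutral conditions, which should avoid base-induced loss of isovaleric acid (aromatisation to the benzofuran) and epimerisation at C2.

## Compound list

1 | 5-bromobenzofuran-3(2H)-one | O=C1COc2ccc(Br)cc21 | starting material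
2 | (R)-5-bromo-2,3-dihydrobenzofuran-3-ol | O[C@H]1COc2ccc(Br)cc21 | intermediate
3 | tributyl(1-ethoxyvinyl)stannane | CCCC[Sn](CCCC)(CCCC)C(=C)OCC | starting material
4 | (R)-5-(1-ethoxyvinyl)-2,3-dihydrobenzofuran-3-ol (not isolated) | O[C@H]1COc2ccc(C(=C)OCC)cc21 | intermediate
5 | (R)-5-(2-methyl-1,3-dioxolan-2-yl)-2,3-dihydrobenzofuran-3-ol | O[C@H]1COc2ccc(C3(C)OCCO3)cc21 | intermediate
6 | bromoacetyl bromide | BrCC(Br)=O | starting material
7 | (R)-5-(2-methyl-1,3-dioxolan-2-yl)-2,3-dihydrobenzofuran-3-yl bromoacetate | BrCC(=O)O[C@H]1COc2ccc(C3(C)OCCO3)cc21 | intermediate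
8 | (R)-5-(2-methyl-1,3-dioxolan-2-yl)-2,3-dihydrobenzofuran-3-yl diazoacetate | [N-]=[N+]=CC(=O)O[C@H]1COc2ccc(C3(C)OCCO3)cc21 | intermediate
9 | (3aR,8bR)-7-(2-methyl-1,3-dioxolan-2-yl)-3a,8b-dihydrofuro[3,2-b]benzofuran-2(3H)-one | O=C1C[C@H]2Oc3ccc(C4(C)OCCO4)cc3[C@H]2O1 | intermediate
10 | lithium enolate of 9 (not isolated) | [Li]OC1=C[C@H]2Oc3ccc(C4(C)OCCO4)cc3[C@H]2O1 | intermediate
11 | (3aR,8bR)-3-[(dimethylamino)methyl]-7-(2-methyl-1,3-dioxolan-2-yl)-3a,8b-dihydrofuro[3,2-b]benzofuran-2(3H)-one, C3 not defined (not isolated) | O=C1C(CN(C)C)[C@H]2Oc3ccc(C4(C)OCCO4)cc3[C@H]2O1 | intermediate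
12 | trimethylammonium iodide of 11, C3 not defined (not isolated) | O=C1C(C[N+](C)(C)C)[C@H]2Oc3ccc(C4(C)OCCO4)cc3[C@H]2O1.[I-] | intermediate
13 | (3aR,8bR)-3-methylene-7-(2-methyl-1,3-dioxolan-2-yl)-3a,8b-dihydrofuro[3,2-b]benzofuran-2(3H)-one | O=C1C(=C)[C@H]2Oc3ccc(C4(C)OCCO4)cc3[C@H]2O1 | intermediate
14 | (2R,3R)-2-(3-hydroxyprop-1-en-2-yl)-5-(2-methyl-1,3-dioxolan-2-yl)-2,3-dihydrobenzofuran-3-ol | C=C(CO)[C@H]1Oc2ccc(C3(C)OCCO3)cc2[C@H]1O | intermediate
15 | (2R,3R)-2-[3-(tert-butyldiphenylsilyloxy)prop-1-en-2-yl]-5-(2-methyl-1,3-dioxolan-2-yl)-2,3-dihydrobenzofuran-3-ol | C=C(CO[Si](c1ccccc1)(c1ccccc1)C(C)(C)C)[C@H]1Oc2ccc(C3(C)OCCO3)cc2[C@H]1O | intermediate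
16 | (2R,3R)-2-[3-(tert-butyldiphenylsilyloxy)prop-1-en-2-yl]-5-(2-methyl-1,3-dioxolan-2-yl)-2,3-dihydrobenzofuran-3-yl 3-methylbutanoate | C=C(CO[Si](c1ccccc1)(c1ccccc1)C(C)(C)C)[C@H]1Oc2ccc(C3(C)OCCO3)cc2[C@H]1OC(=O)CC(C)C | intermediate
17 | (2R,3R)-5-acetyl-2-[3-(tert-butyldiphenylsilyloxy)prop-1-en-2-yl]-2,3-dihydrobenzofuran-3-yl 3-methylbutanoate | C=C(CO[Si](c1ccccc1)(c1ccccc1)C(C)(C)C)[C@H]1Oc2ccc(C(C)=O)cc2[C@H]1OC(=O)CC(C)C | intermediate
18 | (2R,3R)-2-[3-(tert-butyldiphenylsilyloxy)prop-1-en-2-yl]-5-[(1S)-1-hydroxyethyl]-2,3-dihydrobenzofuran-3-yl 3-methylbutanoate | C=C(CO[Si](c1ccccc1)(c1ccccc1)C(C)(C)C)[C@H]1Oc2ccc([C@H](C)O)cc2[C@H]1OC(=O)CC(C)C | intermediate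
19 | (2R,3R)-5-[(1S)-1-acetoxyethyl]-2-[3-(tert-butyldiphenylsilyloxy)prop-1-en-2-yl]-2,3-dihydrobenzofuran-3-yl 3-methylbutanoate | C=C(CO[Si](c1ccccc1)(c1ccccc1)C(C)(C)C)[C@H]1Oc2ccc([C@H](C)OC(C)=O)cc2[C@H]1OC(=O)CC(C)C | intermediate
20 | (2R,3R)-5-[(1S)-1-acetoxyethyl]-2-(3-hydroxyprop-1-en-2-yl)-2,3-dihydrobenzofuran-3-yl 3-methylbutanoate | C=C(CO)[C@H]1Oc2ccc([C@H](C)OC(C)=O)cc2[C@H]1OC(=O)CC(C)C | intermediate
21 | (2R,3R)-5-[(1S)-1-acetoxyethyl]-2-(3-oxoprop-1-en-2-yl)-2,3-dihydrobenzofuran-3-yl 3-methylbutanoate | C=C(C=O)[C@H]1Oc2ccc([C@H](C)OC(C)=O)cc2[C@H]1OC(=O)CC(C)C | target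

## Step count and risks

Total step count: 14. Longest linear sequence: 14 steps (1 to 21).

Steps most likely to fail:

**Step 5 (carbene C–H insertion).** The carbene may be used up by dimerisation, by cycloaddition to ring A or by attack on the lone pair of O1 (oxonium ylide and 1,2-shift) faster than it inserts into the C2–H bond, which an aryloxy oxygen activates less than an alkoxy oxygen would. The fallback sets out from 1 and comes back at 9; it makes the C2–Cα bond before the carbinol and sets the cis relationship by dynamic kinetic resolution. Compound 1 is condensed with ethyl glyoxylate on neutral Al2O3 in CH2Cl2 to ethyl (Z)-2-(5-bromo-3-oxobenzofuran-2(3H)-ylidene)acetate F1 (alkene geometry immaterial). Zn in AcOH reduces the doubly activated alkene to racemic ethyl 2-(5-bromo-3-oxo-2,3-dihydrobenzofuran-2-yl)acetate F2. Transfer hydrogenation with RuCl[(S,S)-TsDPEN](p-cymene) in HCO2H/Et3N, during which C2 epimerises through the enol, should give ethyl 2-[(2R,3R)-5-bromo-3-hydroxy-2,3-dihydrobenzofuran-2-yl]acetate F3. This should close, on standing or with a trace of PPTS in warm toluene, to (3aR,8bR)-7-bromo-3a,8b-dihydrofuro[3,2-b]benzofuran-2(3H)-one F4. Stille coupling with 3 (Pd(PPh3)4, toluene, 100 °C) gives (3aR,8bR)-7-(1-ethoxyvinyl)-3a,8b-dihydrofuro[3,2-b]benzofuran-2(3H)-one F5, and ethylene glycol with PPTS as in step 2 leads to 9.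

**Step 6 (α-methylenation).** The lactone enolate may expel the aryloxide O1 (E1cB opening of ring B) before it is aminomethylated, and the butenolide so formed may lose the C3 proton, so that both material and the configuration at C3 are lost. The fallback sets out from 5 and comes back at 13; it builds the activating group for the methylenation into the carbene precursor, so that no unstabilised enolate is needed. Compound 5 is esterified with diethylphosphonoacetic acid (DCC, DMAP, CH2Cl2) to (R)-5-(2-methyl-1,3-dioxolan-2-yl)-2,3-dihydrobenzofuran-3-yl 2-(diethoxyphosphoryl)acetate F6. Diazo transfer with 4-acetamidobenzenesulfonyl azide and DBU in MeCN gives (R)-5-(2-methyl-1,3-dioxolan-2-yl)-2,3-dihydrobenzofuran-3-yl 2-diazo-2-(diethoxyphosphoryl)acetate F7. Rh2(OAc)4 in refluxing 1,2-dichloroethane should insert the acceptor/acceptor carbene into the same C2–H bond to give diethyl [(3aS,8bR)-7-(2-methyl-1,3-dioxolan-2-yl)-2-oxo-2,3,3a,8b-tetrahydrofuro[3,2-b]benzofuran-3-yl]phosphonate F8. Horner–Wadsworth–Emmons reaction with aqueous formaldehyde and K2CO3 in THF at 0 °C then gives 13 through a phosphonate-stabilised anion.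

**Step 11 (reduction of the side-chain ketone).** Hydrogen transfer to the electron-rich p-alkoxyaryl ketone may be slow and incomplete, and long exposure to the acidic formate medium may erode the configuration of the ionisable benzylic carbinol. The fallback sets out from 17 and comes back at 18: Corey–Bakshi–Shibata reduction with (R)-2-methyl-CBS-oxazaborolidine (0.2 equiv) and catecholborane in toluene at −78 °C. This is a stoichiometric borane reduction under oxazaborolidine control that runs at low temperature and should leave the alkene and the esters alone. It makes no new compound (F0).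

## Further compounds

F1 | step 5 | ethyl (Z)-2-(5-bromo-3-oxobenzofuran-2(3H)-ylidene)acetate | CCOC(=O)/C=C1\Oc2ccc(Br)cc2C1=O
F2 | step 5 | ethyl 2-(5-bromo-3-oxo-2,3-dihydrobenzofuran-2-yl)acetate (racemic) | CCOC(=O)CC1Oc2ccc(Br)cc2C1=O
F3 | step 5 | ethyl 2-[(2R,3R)-5-bromo-3-hydroxy-2,3-dihydrobenzofuran-2-yl]acetate | CCOC(=O)C[C@H]1Oc2ccc(Br)cc2[C@H]1O
F4 | step 5 | (3aR,8bR)-7-bromo-3a,8b-dihydrofuro[3,2-b]benzofuran-2(3H)-one | O=C1C[C@H]2Oc3ccc(Br)cc3[C@H]2O1
F5 | step 5 | (3aR,8bR)-7-(1-ethoxyvinyl)-3a,8b-dihydrofuro[3,2-b]benzofuran-2(3H)-one | O=C1C[C@H]2Oc3ccc(C(=C)OCC)cc3[C@H]2O1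
F6 | step 6 | (R)-5-(2-methyl-1,3-dioxolan-2-yl)-2,3-dihydrobenzofuran-3-yl 2-(diethoxyphosphoryl)acetate | CCOP(=O)(OCC)CC(=O)O[C@H]1COc2ccc(C3(C)OCCO3)cc21
F7 | step 6 | (R)-5-(2-methyl-1,3-dioxolan-2-yl)-2,3-dihydrobenzofuran-3-yl 2-diazo-2-(diethoxyphosphoryl)acetate | CCOP(=O)(OCC)C(=[N+]=[N-])C(=O)O[C@H]1COc2ccc(C3(C)OCCO3)cc21
F8 | step 6 | diethyl [(3aS,8bR)-7-(2-methyl-1,3-dioxolan-2-yl)-2-oxo-2,3,3a,8b-tetrahydrofuro[3,2-b]benzofuran-3-yl]phosphonate (C3 not defined) | O=C1C(P(=O)(OCC)OCC)[C@H]2Oc3ccc(C4(C)OCCO4)cc3[C@H]2O1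
F0 | step 11 | none | none
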